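The oxepane (O1, quaternary C2, carbinol C3, alkylidene C6) is disconnected across the C4–C5 and C6–C7 ring bonds into an α-alkoxy methyl ketone, whose ether oxygen carries a tributylstannylmethyl group, and a four-carbon (E)-2-iodoallyl bromide. In one flask the ketone enolate is allylated (C4–C5) and a palladium-catalysed Stille coupling joins the O-bound methylene to the vinyl iodide (C6–C7), closing the ring and transferring the E geometry of the exocyclic alkene by retention. The step exploits C4 being α to a C3 carbonyl and C7 being an α-oxygenated sp3 carbon. C2 derives from (R)-lactic acid; C3 and the side-chain centres are set by catalyst or reagent control.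

Key step: step 10

Remark (assumption): 5-iodo-2-methylpent-2-ene, tributyl(iodomethyl)stannane and (+)-B-methoxydiisopinocampheylborane are taken as commercial, and the (R)-BINAP sense in step 14 is assigned by analogy with tiglic-type substrates (the antipodal ligand would be used if the sense proves opposite).

Step 1
Reactants: 1 (R)-lactic acid; 2 pivalaldehyde
Product: 3 (2R,5R)-2-tert-butyl-5-methyl-1,3-dioxolan-4-one
Conditions: p-TsOH (cat.), pentane, reflux (Dean–Stark); crystallisation of the cis isomer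
Reagents that add atoms: none
Why: Acid-catalysed acetalisation (Seebach dioxolanone formation) is expected to favour the cis acetal, whose new centre is fixed by the lactate stereocentre.

Step 2
Reactants: 3 (2R,5R)-2-tert-butyl-5-methyl-1,3-dioxolan-4-one; 4 5-iodo-2-methylpent-2-ene
Product: 6 (2R,5S)-2-tert-butyl-5-methyl-5-(4-methylpent-3-en-1-yl)-1,3-dioxolan-4-one, via lithium enolate 5 (not isolated)
Conditions: LiN(i-Pr)2, THF, −78 °C; 4, DMPU, −78 to −30 °C
Reagents that add atoms: none
Why: Seebach self-regeneration of stereocentres: the planar enolate should be alkylated anti to the tert-butyl group, so the acetal centre sets the quaternary carbon (the future C2).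

Step 3
Reactants: 6 (2R,5S)-2-tert-butyl-5-methyl-5-(4-methylpent-3-en-1-yl)-1,3-dioxolan-4-one
Product: 7 (2S)-2-hydroxy-N-methoxy-N,2,6-trimethylhept-5-enamide
Conditions: MeNH(OMe)·HCl, i-PrMgCl, THF, −20 to 0 °C
Reagents that add atoms: N,O-dimethylhydroxylamine hydrochloride, CNOC.Cl
Why: Weinreb aminolysis of the activated acyl acetal by the chloromagnesium amide should release pivalaldehyde and the tertiary alcohol without touching the stereocentre.

Step 4
Reactants: 7 (2S)-2-hydroxy-N-methoxy-N,2,6-trimethylhept-5-enamide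
Product: 8 (2S)-N-methoxy-N,2,6-trimethyl-2-[(tributylstannyl)methoxy]hept-5-enamide
Conditions: KH, 18-crown-6, THF, 0 °C; Bu3SnCH2I, 0 to 25 °C
Reagents that add atoms: tributyl(iodomethyl)stannane, CCCC[Sn](CCCC)(CCCC)CI
Why: Williamson etherification of the tertiary potassium alkoxide with the primary iodide (Still stannylmethyl ether synthesis) should be clean because the amide has no α-hydrogen.

Step 5
Reactants: 8 (2S)-N-methoxy-N,2,6-trimethyl-2-[(tributylstannyl)methoxy]hept-5-enamide
Product: 9 (3S)-3,7-dimethyl-3-[(tributylstannyl)methoxy]oct-6-en-2-one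
Conditions: MeMgBr, THF, 0 °C
Reagents that add atoms: methylmagnesium bromide, C[Mg]Br
Why: Weinreb ketone synthesis: the chelated tetrahedral intermediate should stop at the methyl ketone, and the Grignard reagent does not cleave carbon–tin bonds.

Step 6
Reactants: 10 but-2-yne-1,4-diol
Product: 11 (E)-2-(tributylstannyl)but-2-ene-1,4-diol
Conditions: Bu3SnH, PdCl2(PPh3)2 (2 mol%), THF, 25 °C
Reagents that add atoms: tributyltin hydride, CCCC[SnH](CCCC)CCCC
Why: Palladium-catalysed syn-hydrostannation of the symmetrical alkyne should give the E-vinylstannane (tin cis to hydrogen) with no regiochemical issue.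

Step 7
Reactants: 11 (E)-2-(tributylstannyl)but-2-ene-1,4-diol
Product: 12 (E)-4-[(tert-butyldimethylsilyl)oxy]-2-(tributylstannyl)but-2-en-1-ol
Conditions: TBSCl (1.0 equiv), imidazole, CH2Cl2, −20 °C
Reagents that add atoms: tert-butyldimethylsilyl chloride, CC(C)(C)[Si](C)(C)Cl
Why: Selective monosilylation should occur at the less hindered hydroxyl, remote from the bulky tributylstannyl group.

Step 8
Reactants: 12 (E)-4-[(tert-butyldimethylsilyl)oxy]-2-(tributylstannyl)but-2-en-1-ol
Product: 13 (E)-4-[(tert-butyldimethylsilyl)oxy]-2-iodobut-2-en-1-ol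
Conditions: I2, CH2Cl2, 0 °C
Reagents that add atoms: iodine, II
Why: Iododestannylation proceeds with retention of alkene geometry, placing iodine cis to the vinylic hydrogen.

Step 9
Reactants: 13 (E)-4-[(tert-butyldimethylsilyl)oxy]-2-iodobut-2-en-1-ol
Product: 14 {[(E)-4-bromo-3-iodobut-2-en-1-yl]oxy}(tert-butyl)dimethylsilane
Conditions: CBr4, PPh3, CH2Cl2, 0 °C
Reagents that add atoms: tetrabromomethane, BrC(Br)(Br)Br
Why: Appel bromination of the primary allylic alcohol is neutral and should leave the vinyl iodide and silyl ether untouched.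

Step 10
Reactants: 9 (3S)-3,7-dimethyl-3-[(tributylstannyl)methoxy]oct-6-en-2-one; 14 {[(E)-4-bromo-3-iodobut-2-en-1-yl]oxy}(tert-butyl)dimethylsilane
Product: 17 (2S,6E)-6-{2-[(tert-butyldimethylsilyl)oxy]ethylidene}-2-methyl-2-(4-methylpent-3-en-1-yl)oxepan-3-one, via lithium enolate 15 (not isolated), via iodo ketone 16 (not isolated)
Conditions: LiN(i-Pr)2, THF, −78 °C; 14, DMPU, −78 to −20 °C; then Pd2(dba)3 (5 mol%), AsPh3, CuI, DMF, 60 °C, 0.005 M
Reagents that add atoms: none
Why: Deprotonation can occur only at the methyl group of 9 (the other α-carbon is quaternary), and enolate 15 displaces the primary allylic bromide of 14 by SN2 to form the C4–C5 bond (16); zerovalent palladium then inserts into the vinyl C–I bond, the alkoxymethyl group is transferred from tin (assisted by CuI) and reductive elimination forms the C6–C7 bond. The closest known reaction types are the kinetic alkylation of methyl ketone enolates with allylic halides and the Kosugi–Migita–Stille coupling of (alkoxymethyl)stannanes with vinyl halides, here run intramolecularly in the same flask. The seven-membered ring closes at C6–C7 by reductive elimination from an eight-membered palladacycle, leaving the alkene exocyclic to the new ring. No new stereocentre is formed: C2 is untouched, and the E geometry comes from 14 because oxidative addition, transmetallation and reductive elimination all retain configuration at the sp2 carbon. The step needs C- over O-alkylation and SN2 over SN2' (lithium enolate, unhindered primary bromide), monoalkylation (bromide limiting, low temperature), transfer of the α-oxygenated methylene rather than butyl from tin (the known preference), and high dilution in the second stage to suppress intermolecular coupling.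

Step 11
Reactants: 17 (2S,6E)-6-{2-[(tert-butyldimethylsilyl)oxy]ethylidene}-2-methyl-2-(4-methylpent-3-en-1-yl)oxepan-3-one
Product: 18 (2S,3R,6E)-6-{2-[(tert-butyldimethylsilyl)oxy]ethylidene}-2-methyl-2-(4-methylpent-3-en-1-yl)oxepan-3-ol
Conditions: (S)-2-methyl-CBS-oxazaborolidine (0.2 equiv), catecholborane, toluene, −78 °C
Reagents that add atoms: none
Why: Corey–Bakshi–Shibata reduction: with quaternary C2 as the large and ring C4 as the small substituent, the (S)-catalyst should deliver hydride to give the 3R carbinol under catalyst control, and catecholborane does not hydroborate the trisubstituted alkenes.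

Step 12
Reactants: 18 (2S,3R,6E)-6-{2-[(tert-butyldimethylsilyl)oxy]ethylidene}-2-methyl-2-(4-methylpent-3-en-1-yl)oxepan-3-ol
Product: 20 (2S,3R,6E)-6-(2-acetoxyethylidene)-2-methyl-2-(4-methylpent-3-en-1-yl)oxepan-3-yl acetate, via diol 19 (not isolated)
Conditions: Bu4NF, THF, 0 °C; then Ac2O, pyridine, DMAP, 25 °C
Reagents that add atoms: acetic anhydride, CC(=O)OC(C)=O
Why: Fluoride desilylation followed by acylation of both hydroxyls in one flask is routine and involves no stereocentre.

Step 13
Reactants: 20 (2S,3R,6E)-6-(2-acetoxyethylidene)-2-methyl-2-(4-methylpent-3-en-1-yl)oxepan-3-yl acetate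
Product: 22 (2S,3R,6E)-6-(2-acetoxyethylidene)-2-[(3E)-5-hydroxy-4-methylpent-3-en-1-yl]-2-methyloxepan-3-yl acetate, via enal 21 (not isolated)
Conditions: SeO2 (0.5 equiv), t-BuOOH, CH2Cl2, 25 °C; then NaBH4, MeOH, 0 °C
Reagents that add atoms: selenium dioxide, O=[Se]=O; tert-butyl hydroperoxide, CC(C)(C)OO
Why: Sharpless–Umbreit allylic oxidation (ene reaction then [2,3]-shift) should attack the more nucleophilic side-chain alkene and oxidise the methyl trans to the chain, the ring alkene being deactivated by two allylic C–O bonds, and borohydride returns any over-oxidised enal 21 to the alcohol.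

Step 14
Reactants: 22 (2S,3R,6E)-6-(2-acetoxyethylidene)-2-[(3E)-5-hydroxy-4-methylpent-3-en-1-yl]-2-methyloxepan-3-yl acetate
Product: 23 (2S,3R,6E)-6-(2-acetoxyethylidene)-2-[(4R)-5-hydroxy-4-methylpentyl]-2-methyloxepan-3-yl acetate
Conditions: H2 (100 atm), Ru(OAc)2[(R)-BINAP] (1 mol%), MeOH, 25 °C
Reagents that add atoms: none
Why: Noyori hydroxyl-directed asymmetric hydrogenation of the allylic alcohol should set the methyl-bearing centre by catalyst control and leave the non-coordinating allylic acetate alkene untouched.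

Step 15
Reactants: 23 (2S,3R,6E)-6-(2-acetoxyethylidene)-2-[(4R)-5-hydroxy-4-methylpentyl]-2-methyloxepan-3-yl acetate
Product: 24 (2S,3R,6E)-6-(2-acetoxyethylidene)-2-methyl-2-[(4R)-4-methyl-5-oxopentyl]oxepan-3-yl acetate
Conditions: Dess–Martin periodinane, NaHCO3, CH2Cl2, 0 °C
Reagents that add atoms: none
Why: Dess–Martin oxidation under buffered conditions should give the α-methyl aldehyde without epimerisation.

Step 16
Reactants: 24 (2S,3R,6E)-6-(2-acetoxyethylidene)-2-methyl-2-[(4R)-4-methyl-5-oxopentyl]oxepan-3-yl acetate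
Product: 25 (2S,3R,6E)-6-(2-acetoxyethylidene)-2-[(4R,5R)-5-hydroxy-4-methyloct-7-en-1-yl]-2-methyloxepan-3-yl acetate
Conditions: (+)-Ipc2BOMe, CH2=CHCH2MgBr, Et2O, −78 to 25 °C, Mg salts filtered off; 24, Et2O, −78 °C; NaBO3·4H2O, THF/H2O
Reagents that add atoms: allylmagnesium bromide, C=CC[Mg]Br
Why: Brown allylboration through a chair Zimmerman–Traxler transition state: the (+)-Ipc2B reagent should add to the Re face and override the weak bias of the α-methyl centre, giving the 4R,5R (syn) alcohol.

Step 17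
Reactants: 25 (2S,3R,6E)-6-(2-acetoxyethylidene)-2-[(4R,5R)-5-hydroxy-4-methyloct-7-en-1-yl]-2-methyloxepan-3-yl acetate
Product: 26 (2S,3R,6E)-6-(2-acetoxyethylidene)-2-[(4R,5R)-5-hydroxy-4,8-dimethylnon-7-en-1-yl]-2-methyloxepan-3-yl acetate
Conditions: second-generation Grubbs catalyst (5 mol%), 2-methylbut-2-ene/CH2Cl2, 40 °C
Reagents that add atoms: 2-methylbut-2-ene, CC=C(C)C
Why: Olefin cross-metathesis of the terminal alkene with excess 2-methylbut-2-ene should install the isopropylidene terminus, the trisubstituted ring alkene being inert and no stereocentre being touched.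

Compound list
1 | (R)-lactic acid | C[C@@H](O)C(=O)O | starting material
2 | pivalaldehyde | CC(C)(C)C=O | starting material
3 | (2R,5R)-2-tert-butyl-5-methyl-1,3-dioxolan-4-one | C[C@H]1O[C@@H](C(C)(C)C)OC1=O | intermediate
4 | 5-iodo-2-methylpent-2-ene | CC(C)=CCCI | starting material
5 | lithium (2R)-2-tert-butyl-5-methyl-1,3-dioxol-4-olate | CC1=C([O-])O[C@H](C(C)(C)C)O1.[Li+] | intermediate
6 | (2R,5S)-2-tert-butyl-5-methyl-5-(4-methylpent-3-en-1-yl)-1,3-dioxolan-4-one | C[C@@]1(CCC=C(C)C)O[C@@H](C(C)(C)C)OC1=O | intermediate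
7 | (2S)-2-hydroxy-N-methoxy-N,2,6-trimethylhept-5-enamide | CON(C)C(=O)[C@@](C)(O)CCC=C(C)C | intermediate
8 | (2S)-N-methoxy-N,2,6-trimethyl-2-[(tributylstannyl)methoxy]hept-5-enamide | CON(C)C(=O)[C@@](C)(OC[Sn](CCCC)(CCCC)CCCC)CCC=C(C)C | intermediate
9 | (3S)-3,7-dimethyl-3-[(tributylstannyl)methoxy]oct-6-en-2-one | CC(=O)[C@@](C)(OC[Sn](CCCC)(CCCC)CCCC)CCC=C(C)C | intermediate
10 | but-2-yne-1,4-diol | OCC#CCO | starting material
11 | (E)-2-(tributylstannyl)but-2-ene-1,4-diol | OC/C=C(\CO)[Sn](CCCC)(CCCC)CCCC | intermediate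
12 | (E)-4-[(tert-butyldimethylsilyl)oxy]-2-(tributylstannyl)but-2-en-1-ol | CC(C)(C)[Si](C)(C)OC/C=C(\CO)[Sn](CCCC)(CCCC)CCCC | intermediate
13 | (E)-4-[(tert-butyldimethylsilyl)oxy]-2-iodobut-2-en-1-ol | CC(C)(C)[Si](C)(C)OC/C=C(\CO)I | intermediate
14 | {[(E)-4-bromo-3-iodobut-2-en-1-yl]oxy}(tert-butyl)dimethylsilane | CC(C)(C)[Si](C)(C)OC/C=C(\CBr)I | intermediate
15 | lithium (3S)-3,7-dimethyl-3-[(tributylstannyl)methoxy]octa-1,6-dien-2-olate | C=C([O-])[C@@](C)(OC[Sn](CCCC)(CCCC)CCCC)CCC=C(C)C.[Li+] | intermediate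
16 | (2E,7S)-1-[(tert-butyldimethylsilyl)oxy]-3-iodo-7,11-dimethyl-7-[(tributylstannyl)methoxy]dodeca-2,10-dien-6-one | CC(C)(C)[Si](C)(C)OC/C=C(\CCC(=O)[C@@](C)(OC[Sn](CCCC)(CCCC)CCCC)CCC=C(C)C)I | intermediate
17 | (2S,6E)-6-{2-[(tert-butyldimethylsilyl)oxy]ethylidene}-2-methyl-2-(4-methylpent-3-en-1-yl)oxepan-3-one | CC(C)(C)[Si](C)(C)OC/C=C1\CCC(=O)[C@](C)(CCC=C(C)C)OC1 | intermediate
18 | (2S,3R,6E)-6-{2-[(tert-butyldimethylsilyl)oxy]ethylidene}-2-methyl-2-(4-methylpent-3-en-1-yl)oxepan-3-ol | CC(C)(C)[Si](C)(C)OC/C=C1\CC[C@@H](O)[C@](C)(CCC=C(C)C)OC1 | intermediate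
19 | (2S,3R,6E)-6-(2-hydroxyethylidene)-2-methyl-2-(4-methylpent-3-en-1-yl)oxepan-3-ol | OC/C=C1\CC[C@@H](O)[C@](C)(CCC=C(C)C)OC1 | intermediate
20 | (2S,3R,6E)-6-(2-acetoxyethylidene)-2-methyl-2-(4-methylpent-3-en-1-yl)oxepan-3-yl acetate | CC(=O)OC/C=C1\CC[C@@H](OC(C)=O)[C@](C)(CCC=C(C)C)OC1 | intermediate
21 | (2S,3R,6E)-6-(2-acetoxyethylidene)-2-methyl-2-[(3E)-4-methyl-5-oxopent-3-en-1-yl]oxepan-3-yl acetate | CC(=O)OC/C=C1\CC[C@@H](OC(C)=O)[C@](C)(CC/C=C(\C)C=O)OC1 | intermediate
22 | (2S,3R,6E)-6-(2-acetoxyethylidene)-2-[(3E)-5-hydroxy-4-methylpent-3-en-1-yl]-2-methyloxepan-3-yl acetate | CC(=O)OC/C=C1\CC[C@@H](OC(C)=O)[C@](C)(CC/C=C(\C)CO)OC1 | intermediate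
23 | (2S,3R,6E)-6-(2-acetoxyethylidene)-2-[(4R)-5-hydroxy-4-methylpentyl]-2-methyloxepan-3-yl acetate | CC(=O)OC/C=C1\CC[C@@H](OC(C)=O)[C@](C)(CCC[C@@H](C)CO)OC1 | intermediate
24 | (2S,3R,6E)-6-(2-acetoxyethylidene)-2-methyl-2-[(4R)-4-methyl-5-oxopentyl]oxepan-3-yl acetate | CC(=O)OC/C=C1\CC[C@@H](OC(C)=O)[C@](C)(CCC[C@@H](C)C=O)OC1 | intermediate
25 | (2S,3R,6E)-6-(2-acetoxyethylidene)-2-[(4R,5R)-5-hydroxy-4-methyloct-7-en-1-yl]-2-methyloxepan-3-yl acetate | CC(=O)OC/C=C1\CC[C@@H](OC(C)=O)[C@](C)(CCC[C@@H](C)[C@H](O)CC=C)OC1 | intermediate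
26 | (2S,3R,6E)-6-(2-acetoxyethylidene)-2-[(4R,5R)-5-hydroxy-4,8-dimethylnon-7-en-1-yl]-2-methyloxepan-3-yl acetate | CC(=O)OC/C=C1\CC[C@@H](OC(C)=O)[C@](C)(CCC[C@@H](C)[C@H](O)CC=C(C)C)OC1 | target

Total step count: 17
Longest linear sequence: 13 steps (steps 1–5 and 10–17)

Steps most likely to fail

Step 10. In the ring-closing stage, intermolecular coupling or slow transfer of the alkoxymethyl group from tin may outrun cyclisation, and over-alkylation may erode the first stage. The fallback makes the two bonds in separate operations and closes the ring by the enolate alkylation instead. It sets out from 9 and 13: intermolecular Stille coupling (Pd2(dba)3, AsPh3, CuI, DMF) would give (3S)-3-{[(2E)-4-[(tert-butyldimethylsilyl)oxy]-2-(hydroxymethyl)but-2-en-1-yl]oxy}-3,7-dimethyloct-6-en-2-one F1. Appel bromination (CBr4, PPh3) would then give (3S)-3-{[(2Z)-2-(bromomethyl)-4-[(tert-butyldimethylsilyl)oxy]but-2-en-1-yl]oxy}-3,7-dimethyloct-6-en-2-one F2. LiN(SiMe3)2 in THF at high dilution should close the oxepane by intramolecular C-alkylation, returning to the route at 17.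

Step 14. Enantiofacial discrimination may be insufficient for this 2-methyl-substituted allylic alcohol. The fallback relays the methyl centre from the carbinol by substrate control instead. It sets out from 22: MnO2 oxidation gives enal 21, and Brown allylation with (+)-Ipc2BOMe/CH2=CHCH2MgBr would give (2S,3R,6E)-6-(2-acetoxyethylidene)-2-[(3E,5R)-5-hydroxy-4-methylocta-3,7-dien-1-yl]-2-methyloxepan-3-yl acetate F3. Cross-metathesis with 2-methylbut-2-ene would give (2S,3R,6E)-6-(2-acetoxyethylidene)-2-[(3E,5R)-5-hydroxy-4,8-dimethylnona-3,7-dien-1-yl]-2-methyloxepan-3-yl acetate F4. Hydroxyl-directed hydrogenation with [Rh(nbd)(dppb)]BF4 and H2 should deliver hydrogen syn to the hydroxyl in the conformer that minimises A(1,2) strain and give the syn methyl/hydroxyl pair, returning to the route at 26.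

Step 13. Site selectivity may be lost (oxidation at the allylic positions of the ring alkene) or the alcohol may over-oxidise. The fallback builds the oxygenated terminus by cleavage and olefination. It sets out from 20: ozonolysis limited to the electron-rich side-chain alkene (O3, CH2Cl2, −78 °C, one equivalent; Me2S) would give (2S,3R,6E)-6-(2-acetoxyethylidene)-2-methyl-2-(3-oxopropyl)oxepan-3-yl acetate F5. Wittig reaction with 2-(triphenylphosphoranylidene)propanal should give the E-enal 21, and NaBH4 reduction returns to the route at 22.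

Further compounds
F1 | step 10 | (3S)-3-{[(2E)-4-[(tert-butyldimethylsilyl)oxy]-2-(hydroxymethyl)but-2-en-1-yl]oxy}-3,7-dimethyloct-6-en-2-one | CC(=O)[C@@](C)(OC/C(CO)=C/CO[Si](C)(C)C(C)(C)C)CCC=C(C)C
F2 | step 10 | (3S)-3-{[(2Z)-2-(bromomethyl)-4-[(tert-butyldimethylsilyl)oxy]but-2-en-1-yl]oxy}-3,7-dimethyloct-6-en-2-one | CC(=O)[C@@](C)(OC/C(CBr)=C/CO[Si](C)(C)C(C)(C)C)CCC=C(C)C
F3 | step 14 | (2S,3R,6E)-6-(2-acetoxyethylidene)-2-[(3E,5R)-5-hydroxy-4-methylocta-3,7-dien-1-yl]-2-methyloxepan-3-yl acetate | CC(=O)OC/C=C1\CC[C@@H](OC(C)=O)[C@](C)(CC/C=C(\C)[C@H](O)CC=C)OC1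
F4 | step 14 | (2S,3R,6E)-6-(2-acetoxyethylidene)-2-[(3E,5R)-5-hydroxy-4,8-dimethylnona-3,7-dien-1-yl]-2-methyloxepan-3-yl acetate | CC(=O)OC/C=C1\CC[C@@H](OC(C)=O)[C@](C)(CC/C=C(\C)[C@H](O)CC=C(C)C)OC1
F5 | step 13 | (2S,3R,6E)-6-(2-acetoxyethylidene)-2-methyl-2-(3-oxopropyl)oxepan-3-yl acetate | CC(=O)OC/C=C1\CC[C@@H](OC(C)=O)[C@](C)(CCC=O)OC1
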